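Everything rests on dismantling quinone ring A (C1–C4, C4a, C8a) at C3–C4, C1–C2 and C1–C8a. One Dötz benzannulation joins three components. These are an aryl(methoxy)carbene chromium complex (C4 plus ring B), a terminal alkyne that already carries the (R)-C1' centre (C2, C3), and one CO ligand (C1). Alkyne insertion makes the C3–C4 bond and the sequence closes ring A; oxidative work-up delivers the quinone. The step exploits the para C1/C4 dioxygenation of ring A, the size gap between H on C3 and the side chain on C2, and the symmetric 5,8-dioxygenated ring B with one free ortho carbon. Deprotection gives shikonin, acylated last with the labile (Z)-dienoic acid.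

Key step: step 7

Assumption: the naphthazarin tautomers of 17 and 24 interconvert fast, so the structure with the side chain on the quinone ring stands for both. Atom numbers are naphthoquinone C1–C8a (side chain on C2) and side chain C1'–C5'; ring A is the quinone ring and ring B the dihydroxybenzene ring.

Step 1
Reactants: 1 4-methylpent-3-enoic acid
Product: 3 N-methoxy-N,4-dimethylpent-3-enamide, via acyl imidazolide 2 (not isolated)
Conditions: 1,1'-carbonyldiimidazole, CH2Cl2, 0 °C to rt; then MeNHOMe·HCl, rt
Reagents that add atoms: N,O-dimethylhydroxylamine hydrochloride, CNOC.Cl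
Why: Weinreb amide formation through the acyl imidazolide runs under nearly neutral conditions, so the β,γ-double bond should stay out of conjugation.

Step 2
Reactants: 3 N-methoxy-N,4-dimethylpent-3-enamide; 4 ethynylmagnesium bromide
Product: 5 6-methylhept-5-en-1-yn-3-one
Conditions: THF, −20 to 0 °C; inverse quench into cold aq NaHSO4
Reagents that add atoms: none
Why: Weinreb ketone synthesis, in which the chelated tetrahedral magnesium adduct lasts until the cold acidic quench and so blocks over-addition, double-bond migration and conjugate addition of the released amine to the ynone.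

Step 3
Reactants: 5 6-methylhept-5-en-1-yn-3-one
Product: 7 (R)-6-methylhept-5-en-1-yn-3-ol, via B-alkoxy-9-BBN borinate 6 (not isolated)
Conditions: (R)-Alpine-Borane [B-isopinocampheyl-9-BBN from (+)-α-pinene], neat, rt; then HOCH2CH2NH2, Et2O, 0 °C
Reagents that add atoms: none
Why: Midland reduction, in which the pinanyl C–H hydride is passed on through a boat-like six-membered transition state with the slim ethynyl group facing the pinane methyl group; the reagent from (+)-α-pinene should therefore set the (R) carbinol centre, and alkynyl ketones react fast enough that alkene and alkyne are not hydroborated.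

Step 4
Reactants: 7 (R)-6-methylhept-5-en-1-yn-3-ol
Product: 8 (R)-3-(tert-butyldimethylsilyloxy)-6-methylhept-5-en-1-yne
Conditions: TBSCl, imidazole, DMF, rt
Reagents that add atoms: tert-butyldimethylsilyl chloride, CC(C)(C)[Si](C)(C)Cl
Why: Imidazole-promoted O-silylation masks the propargylic alcohol without touching the C–O bond, so the configuration is kept.

Step 5
Reactants: 9 hydroquinone
Product: 10 1,4-bis(methoxymethoxy)benzene
Conditions: MOMCl, i-Pr2NEt, CH2Cl2, 0 °C to rt
Reagents that add atoms: chloromethyl methyl ether, COCCl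
Why: Williamson-type O-alkylation of both phenols with the reactive α-chloro ether gives acetals that direct the lithiation of step 6 and leave under mild acid in step 8.

Step 6
Reactants: 10 1,4-bis(methoxymethoxy)benzene; 11 Cr(CO)6
Product: 14 pentacarbonyl{[2,5-bis(methoxymethoxy)phenyl](methoxy)carbene}chromium, via aryllithium 12 (not isolated), via lithium acylchromate 13 (not isolated)
Conditions: n-BuLi, THF, 0 °C; Cr(CO)6, 0 °C to rt; then Me3OBF4, CH2Cl2, rt
Reagents that add atoms: trimethyloxonium tetrafluoroborate, C[O+](C)C.F[B-](F)(F)F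
Why: Directed ortho-metalation followed by the Fischer carbene synthesis; all four ring C–H bonds of 10 are equivalent and flanked by a MOM director, so a single aryllithium forms, adds to a CO ligand, and the acylate oxygen is methylated by the hard oxonium salt.

Step 7
Reactants: 14 pentacarbonyl{[2,5-bis(methoxymethoxy)phenyl](methoxy)carbene}chromium; 8 (R)-3-(tert-butyldimethylsilyloxy)-6-methylhept-5-en-1-yne
Product: 16 (R)-2-[1-(tert-butyldimethylsilyloxy)-4-methylpent-3-enyl]-5,8-bis(methoxymethoxy)-1,4-naphthoquinone, via tricarbonylchromium naphthol complex 15 (not isolated)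
Conditions: THF, 50 °C, Ar; then (NH4)2Ce(NO3)6, MeCN/H2O, 0 °C
Reagents that add atoms: water, O
Why: Dötz benzannulation, a formal [3+2+1] assembly on zerovalent chromium: thermal loss of a cis CO from 14 lets alkyne 8 bind and insert into the Cr=C bond, which forms the C3–C4 bond, and a CO ligand then migrates to the new vinylcarbene carbon (C1–C2 bond) to give an η4-vinylketene. Ring A closes by 6π electrocyclisation of this aryl-conjugated vinylketene onto the only free ortho carbon of the aryl group (C1–C8a bond), and tautomerisation gives the 4-methoxy-1-naphthol complex 15. Regioselectivity comes from the substrate: as is general for terminal alkynes, the CH terminus of 8 binds to the carbene carbon and the bulky CH(OTBS)CH2CH=CMe2 group ends up next to the CO-derived C1, and the minor orientation would give the same quinone 16 after oxidation because ring B is symmetric. No stereocentre is created; C1' is a spectator under these neutral conditions, and the planar-chiral diastereomers of 15 converge once the metal is stripped. Chemoselectivity is secured because the trisubstituted C3'=C4' alkene stands in a 1,5-relationship to the alkyne, too short for intramolecular cyclopropanation, and because THF and the methoxycarbene favour CO insertion over indene formation. (NH4)2Ce(NO3)6 then removes chromium and oxidises only ring A, whose free C1–OH and C4–OMe make it far easier to oxidise than the bis-acetal ring B, with water supplying the C4 carbonyl oxygen.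

Step 8
Reactants: 16 (R)-2-[1-(tert-butyldimethylsilyloxy)-4-methylpent-3-enyl]-5,8-bis(methoxymethoxy)-1,4-naphthoquinone
Product: 17 shikonin, (R)-5,8-dihydroxy-2-(1-hydroxy-4-methylpent-3-enyl)-1,4-naphthoquinone
Conditions: 2 M aq H2SO4, THF, rt, Ar, dark
Reagents that add atoms: none
Why: Acid hydrolysis of the two aryl MOM acetals (activated by the peri quinone carbonyls) and of the secondary silyl ether breaks only O–CH2 and O–Si bonds, so C1' keeps its configuration, and the non-nucleophilic counter-ion cannot add to the quinone.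

Step 9
Reactants: 18 but-3-yn-1-ol; 19 2-bromopropene
Product: 20 5-methylhex-5-en-3-yn-1-ol
Conditions: PdCl2(PPh3)2 (cat.), CuI (cat.), Et3N, rt to 40 °C, Ar
Reagents that add atoms: none
Why: Sonogashira coupling of a terminal alkyne with an unhindered vinyl bromide tolerates the free alcohol and builds the whole carbon chain of the acid.

Step 10
Reactants: 20 5-methylhex-5-en-3-yn-1-ol
Product: 21 (Z)-5-methylhexa-3,5-dien-1-ol
Conditions: Zn dust activated with Cu(OAc)2 and AgNO3, MeOH/H2O, 40 °C
Reagents that add atoms: none
Why: Boland reduction, in which activated zinc delivers two hydrogens syn to the conjugated triple bond only; this sets the (Z) C3=C4 geometry and leaves the 1,1-disubstituted alkene untouched.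

Step 11
Reactants: 21 (Z)-5-methylhexa-3,5-dien-1-ol
Product: 23 (Z)-5-methylhexa-3,5-dienoic acid, via (Z)-dienal 22 (not isolated)
Conditions: TEMPO (cat.), PhI(OAc)2, MeCN/H2O, 0 °C to rt
Reagents that add atoms: water, O
Why: Oxoammonium-catalysed oxidation takes the primary alcohol through the aldehyde hydrate to the acid in a weakly acidic medium, where the β,γ-unsaturated aldehyde is consumed faster than it can enolise, so position and geometry of the diene should hold.

Step 12
Reactants: 17 shikonin; 23 (Z)-5-methylhexa-3,5-dienoic acid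
Product: 24 (1R)-1-(5,8-dihydroxy-1,4-dioxo-1,4-dihydronaphthalen-2-yl)-4-methylpent-3-enyl (3Z)-5-methylhexa-3,5-dienoate
Conditions: DCC, DMAP (cat.), CH2Cl2, −10 to 0 °C, dark
Reagents that add atoms: none
Why: Steglich esterification acylates only the C1' alcohol, because both phenols are locked in strong hydrogen bonds to the quinone carbonyls; the C1'–O bond is not broken, so (R) is retained, and the low temperature with little DMAP limits α-deprotonation and any [1,5]-hydrogen shift of the (Z)-diene.

Compound list
1 | 4-methylpent-3-enoic acid | CC(C)=CCC(=O)O | starting material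
2 | 1-(4-methylpent-3-enoyl)imidazole | CC(C)=CCC(=O)n1ccnc1 | intermediate
3 | N-methoxy-N,4-dimethylpent-3-enamide | CC(C)=CCC(=O)N(C)OC | intermediate
4 | ethynylmagnesium bromide | C#C[Mg]Br | starting material
5 | 6-methylhept-5-en-1-yn-3-one | C#CC(=O)CC=C(C)C | intermediate
6 | 9-[(R)-6-methylhept-5-en-1-yn-3-yloxy]-9-borabicyclo[3.3.1]nonane | B1(C2CCCC1CCC2)O[C@H](CC=C(C)C)C#C | intermediate
7 | (R)-6-methylhept-5-en-1-yn-3-ol | O[C@H](CC=C(C)C)C#C | intermediate
8 | (R)-3-(tert-butyldimethylsilyloxy)-6-methylhept-5-en-1-yne | CC(C)(C)[Si](C)(C)O[C@H](CC=C(C)C)C#C | intermediate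
9 | hydroquinone | Oc1ccc(O)cc1 | starting material
10 | 1,4-bis(methoxymethoxy)benzene | COCOc1ccc(OCOC)cc1 | intermediate
11 | chromium hexacarbonyl, Cr(CO)6 | [Cr].[C-]#[O+].[C-]#[O+].[C-]#[O+].[C-]#[O+].[C-]#[O+].[C-]#[O+] | starting material
12 | 2,5-bis(methoxymethoxy)phenyllithium | [Li]c1cc(OCOC)ccc1OCOC | intermediate
13 | lithium pentacarbonyl[2,5-bis(methoxymethoxy)benzoyl]chromate | [Li+].[O-]C(=[Cr])c1cc(OCOC)ccc1OCOC.[C-]#[O+].[C-]#[O+].[C-]#[O+].[C-]#[O+].[C-]#[O+] | intermediate
14 | pentacarbonyl{[2,5-bis(methoxymethoxy)phenyl](methoxy)carbene}chromium | COC(=[Cr])c1cc(OCOC)ccc1OCOC.[C-]#[O+].[C-]#[O+].[C-]#[O+].[C-]#[O+].[C-]#[O+] | intermediate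
15 | tricarbonylchromium complex of (R)-2-[1-(tert-butyldimethylsilyloxy)-4-methylpent-3-enyl]-4-methoxy-5,8-bis(methoxymethoxy)naphthalen-1-ol (both planar-chiral diastereomers) | CC(C)(C)[Si](C)(C)O[C@H](CC=C(C)C)c1cc(OC)c2c(OCOC)ccc(OCOC)c2c1O.[Cr].[C-]#[O+].[C-]#[O+].[C-]#[O+] | intermediate
16 | (R)-2-[1-(tert-butyldimethylsilyloxy)-4-methylpent-3-enyl]-5,8-bis(methoxymethoxy)-1,4-naphthoquinone | CC(C)(C)[Si](C)(C)O[C@H](CC=C(C)C)C1=CC(=O)c2c(OCOC)ccc(OCOC)c2C1=O | intermediate
17 | shikonin, (R)-5,8-dihydroxy-2-(1-hydroxy-4-methylpent-3-enyl)-1,4-naphthoquinone | O[C@H](CC=C(C)C)C1=CC(=O)c2c(O)ccc(O)c2C1=O | intermediate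
18 | but-3-yn-1-ol | C#CCCO | starting material
19 | 2-bromopropene | C=C(C)Br | starting material
20 | 5-methylhex-5-en-3-yn-1-ol | C=C(C)C#CCCO | intermediate
21 | (Z)-5-methylhexa-3,5-dien-1-ol | C=C(C)/C=C\CCO | intermediate
22 | (Z)-5-methylhexa-3,5-dienal | C=C(C)/C=C\CC=O | intermediate
23 | (Z)-5-methylhexa-3,5-dienoic acid | C=C(C)/C=C\CC(=O)O | intermediate
24 | (1R)-1-(5,8-dihydroxy-1,4-dioxo-1,4-dihydronaphthalen-2-yl)-4-methylpent-3-enyl (3Z)-5-methylhexa-3,5-dienoate | C=C(C)/C=C\CC(=O)O[C@H](CC=C(C)C)C1=CC(=O)c2c(O)ccc(O)c2C1=O | target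

Total step count: 12. Longest linear sequence: 7 steps (1, 2, 3, 4, 7, 8, 12).

Steps most likely to fail

Step 7. After alkyne insertion the vinylcarbene may cyclise without CO insertion (indene formation), which electron-rich ortho-alkoxyaryl carbenes favour. The C1'–O bond may also ionise in the electron-rich naphthol complex. The fallback sets out from 8 and 12 and comes back at 16; it closes the same C3–C4 bond by a metal-free electrocyclic ring expansion. Bromoboration of 8 with B-bromo-9-BBN and protonolysis with AcOH gives the 2-bromoalkene F1. Aryllithium 12 is quenched with BrCH2CH2Br to give the aryl bromide F2. LiTMP turns F2 into the symmetric aryne, which 1,1-dimethoxyethene traps in a [2+2] cycloaddition as the benzocyclobutenone acetal F3. Mild hydrolysis on wet SiO2 with oxalic acid gives the benzocyclobutenone F4. Wohl–Ziegler bromination (NBS, AIBN) gives the gem-dibromide F5, and AgNO3-assisted hydrolysis gives the benzocyclobutenedione F6. Bromine–lithium exchange on F1 (t-BuLi, −78 °C) and addition to one of the two equivalent carbonyl groups of F6 gives the 2-alkenyl-2-hydroxybenzocyclobutenone F7 as a mixture of carbinol epimers. In toluene at 110 °C both epimers should open conrotatorily, with OH turning outward, to one dienylketene. A 6π electrocyclisation then joins the ketene carbon (C4) to the CH2 terminus (C3), and tautomerisation gives the hydroquinone F8, which Ag2O oxidises to 16.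

Step 12. The activated acyl donor may lose an α-proton to DMAP, so that the C3=C4 double bond migrates into conjugation or loses its (Z) geometry. The base-sensitive naphthazarin may also degrade. The fallback sets out from 5 and comes back at 24. It makes the ester C–O bond by Mitsunobu inversion, which activates the alcohol and not the acid, and it does so before the quinone exists. (S)-Alpine-Borane reduces 5, by way of the enantiomeric borinate F9, to the (S)-alkynol F10. PPh3, DIAD and acid 23 invert it to the (R)-propargylic ester F11. Benzannulation with 14 as in step 7 passes through the tricarbonylchromium naphthol ester complex F12 and gives the bis-MOM quinone ester F13. MgBr2·OEt2 in CH2Cl2, directed by chelation to the peri carbonyl groups, removes both MOM groups and gives 24.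

Step 8. Once the C1' hydroxyl is free, acid may add it across the C3'=C4' alkene (tetrahydrofuran formation). Acid may also ionise the C1'–O bond, with erosion of configuration. The fallback sets out from 16 and comes back at 17. It removes the two kinds of protecting group in separate, orthogonal operations and keeps the C1' oxygen masked during the Lewis-acid stage. MgBr2·OEt2 (CH2Cl2, 0 °C) cleaves the peri-chelated MOM ethers to give the C1'-O-silyl ether of shikonin F14. Buffered fluoride (HF·pyridine, THF, 0 °C) then frees the alcohol.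

Further compounds
F1 | step 7 | (R)-2-bromo-3-(tert-butyldimethylsilyloxy)-6-methylhepta-1,5-diene | CC(C)(C)[Si](C)(C)O[C@H](CC=C(C)C)C(Br)=C
F2 | step 7 | 2-bromo-1,4-bis(methoxymethoxy)benzene | COCOc1ccc(OCOC)c(Br)c1
F3 | step 7 | 7,7-dimethoxy-2,5-bis(methoxymethoxy)bicyclo[4.2.0]octa-1,3,5-triene | COCOc1ccc(OCOC)c2c1CC2(OC)OC
F4 | step 7 | 2,5-bis(methoxymethoxy)bicyclo[4.2.0]octa-1,3,5-trien-7-one | COCOc1ccc(OCOC)c2c1CC2=O
F5 | step 7 | 8,8-dibromo-2,5-bis(methoxymethoxy)bicyclo[4.2.0]octa-1,3,5-trien-7-one | COCOc1ccc(OCOC)c2c1C(=O)C2(Br)Br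
F6 | step 7 | 2,5-bis(methoxymethoxy)bicyclo[4.2.0]octa-1,3,5-triene-7,8-dione | COCOc1ccc(OCOC)c2c1C(=O)C2=O
F7 | step 7 | 8-[(3R)-3-(tert-butyldimethylsilyloxy)-6-methylhepta-1,5-dien-2-yl]-8-hydroxy-2,5-bis(methoxymethoxy)bicyclo[4.2.0]octa-1,3,5-trien-7-one (both C8 epimers) | CC(C)(C)[Si](C)(C)O[C@H](CC=C(C)C)C(=C)C1(O)C(=O)c2c(OCOC)ccc(OCOC)c21
F8 | step 7 | (R)-2-[1-(tert-butyldimethylsilyloxy)-4-methylpent-3-enyl]-5,8-bis(methoxymethoxy)naphthalene-1,4-diol | CC(C)(C)[Si](C)(C)O[C@H](CC=C(C)C)c1cc(O)c2c(OCOC)ccc(OCOC)c2c1O
F9 | step 12 | 9-[(S)-6-methylhept-5-en-1-yn-3-yloxy]-9-borabicyclo[3.3.1]nonane | B1(C2CCCC1CCC2)O[C@@H](CC=C(C)C)C#C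
F10 | step 12 | (S)-6-methylhept-5-en-1-yn-3-ol | O[C@@H](CC=C(C)C)C#C
F11 | step 12 | (R)-6-methylhept-5-en-1-yn-3-yl (3Z)-5-methylhexa-3,5-dienoate | C=C(C)/C=C\CC(=O)O[C@H](CC=C(C)C)C#C
F12 | step 12 | tricarbonylchromium complex of (1R)-1-[1-hydroxy-4-methoxy-5,8-bis(methoxymethoxy)naphthalen-2-yl]-4-methylpent-3-enyl (3Z)-5-methylhexa-3,5-dienoate | C=C(C)/C=C\CC(=O)O[C@H](CC=C(C)C)c1cc(OC)c2c(OCOC)ccc(OCOC)c2c1O.[Cr].[C-]#[O+].[C-]#[O+].[C-]#[O+]
F13 | step 12 | (1R)-1-[5,8-bis(methoxymethoxy)-1,4-dioxo-1,4-dihydronaphthalen-2-yl]-4-methylpent-3-enyl (3Z)-5-methylhexa-3,5-dienoate | C=C(C)/C=C\CC(=O)O[C@H](CC=C(C)C)C1=CC(=O)c2c(OCOC)ccc(OCOC)c2C1=O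
F14 | step 8 | (R)-2-[1-(tert-butyldimethylsilyloxy)-4-methylpent-3-enyl]-5,8-dihydroxy-1,4-naphthoquinone | CC(C)(C)[Si](C)(C)O[C@H](CC=C(C)C)C1=CC(=O)c2c(O)ccc(O)c2C1=O
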